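**Retrosynthetic overview**
1. 5 ⇒ 4: the free 7-OH is released from a MOM acetal in the same pot as the coupling.
2. 4 ⇒ 3 + 1: the key disconnection is the vinylic C3–O7′ ether bond, made by Cu-catalysed C–O coupling of a 3-bromocoumarin with the 7-OH of scopoletin.
3. 3 ⇒ 2 ⇒ 1: C3–H bromination of MOM-protected scopoletin, so both halves come from the same purchased coumarin.
4. Ring order: no ring is built. Both benzopyranone bicycles are bought intact in 1.

Assumption: the SMILES contains no stereocentre, stereogenic axis or open-chain C=C. The target is therefore achiral, and there is no enantiomer to select and no stereocentre to set.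

**Route**

Step 1
Reactants: 1 scopoletin (7-hydroxy-6-methoxy-2H-chromen-2-one)
Product: 2 6-methoxy-7-(methoxymethoxy)-2H-chromen-2-one
Conditions: MOMCl (1.3 equiv), K2CO3 (2 equiv), acetone, 0 °C to rt
Reagents that add atoms: chloromethyl methyl ether (MOMCl), COCCl
Why: Williamson-type O-alkylation of the only acidic and nucleophilic site (7-OH, pKa about 8–9) with a very reactive α-chloro ether, under a mild carbonate base that leaves the lactone closed.

Step 2
Reactants: 2 6-methoxy-7-(methoxymethoxy)-2H-chromen-2-one
Product: 3 3-bromo-6-methoxy-7-(methoxymethoxy)-2H-chromen-2-one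
Conditions: NBS (1.05 equiv), NH4OAc (10 mol %), MeCN, rt, dark
Reagents that add atoms: N-bromosuccinimide (NBS), O=C1CCC(=O)N1Br
Why: Electrophilic vinylic bromination (addition–elimination) goes to C3 because C3 is the vinylogous para position of the 7-alkoxy donor, only the slower ortho sites C5 and C8 are free on the ring, and the neutral dark conditions spare the acetal.

Step 3
Reactants: 3 3-bromo-6-methoxy-7-(methoxymethoxy)-2H-chromen-2-one; 1 scopoletin (1.2 equiv)
Product: 5 7-hydroxy-6-methoxy-3-[(6-methoxy-2-oxo-2H-chromen-7-yl)oxy]-2H-chromen-2-one, via MOM-protected bicoumarin ether 4 (not isolated)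
Conditions: CuI (10 mol %), N,N-dimethylglycine (20 mol %), Cs2CO3 (2 equiv), 4 Å MS, 1,4-dioxane, 85 °C, Ar; filter (Celite), concentrate; then cat. conc. HCl, MeOH–CH2Cl2, 45 °C
Reagents that add atoms: none
Why: Proposed new method: an Ullmann–Ma-type Cu(I)/amino-acid-catalysed C(sp2)–O coupling is extended to a bond class where it has, to my knowledge, not been shown, namely the C3–Br bond of a 3-bromocoumarin (an α-bromo-enoate that is also a Michael acceptor and a base-labile lactone) with a 7-hydroxycoumarin as O-nucleophile; caesium scopoletinate forms the ligated cuprate [L·Cu(I)–OAr]−, the weak electron-poor vinylic C–Br bond adds oxidatively (helped by pre-coordination of the lactone C=O), and the Cu(III)(vinyl)(OAr) species reductively eliminates at the ipso carbon to give the C3–O7′ bond, while uncatalysed oxa-Michael addition at C4 reverts by E1cB faster than it can lose HBr and strictly anhydrous carbonate suppresses hydroxide-triggered lactone opening and coumarin-to-benzofuran ring contraction; the closest known reaction type is the CuI/N,N-dimethylglycine coupling of phenols with aryl and simple vinyl halides, and the following acid-catalysed transacetalisation is a standard MOM cleavage that the acid-stable 3-aryloxycoumarin ether survives.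

**Compound list**
1 | scopoletin (7-hydroxy-6-methoxy-2H-chromen-2-one) | COc1cc2ccc(=O)oc2cc1O | starting material
2 | 6-methoxy-7-(methoxymethoxy)-2H-chromen-2-one | COCOc1cc2oc(=O)ccc2cc1OC | intermediate
3 | 3-bromo-6-methoxy-7-(methoxymethoxy)-2H-chromen-2-one | COCOc1cc2oc(=O)c(Br)cc2cc1OC | intermediate
4 | 6-methoxy-7-(methoxymethoxy)-3-[(6-methoxy-2-oxo-2H-chromen-7-yl)oxy]-2H-chromen-2-one (not isolated) | COCOc1cc2oc(=O)c(Oc3cc4oc(=O)ccc4cc3OC)cc2cc1OC | intermediate
5 | 7-hydroxy-6-methoxy-3-[(6-methoxy-2-oxo-2H-chromen-7-yl)oxy]-2H-chromen-2-one (achiral) | COc1cc2cc(Oc3cc4oc(=O)ccc4cc3OC)c(=O)oc2cc1O | target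

**Totals**
Total step count: 3.
Longest linear sequence: 3 (1 → 2 → 3 → 5). Scopoletin enters twice, once as precursor of the electrophile and once as the nucleophile.

**Steps most likely to fail**

1. Step 3 (the new coupling). The risks are no turnover with the weakly nucleophilic, ortho-substituted phenoxide, hydrodebromination, and ring contraction of 3 by adventitious hydroxide. The fallback uses only known chemistry, sets out from 1 and comes back to the route at 5. Compound 1 is O-alkylated with ethyl bromoacetate (K2CO3, acetone, reflux) to ethyl 2-[(6-methoxy-2-oxo-2H-chromen-7-yl)oxy]acetate F1. This is saponified (aq. NaOH, then HCl, which recloses the lactone) to 2-[(6-methoxy-2-oxo-2H-chromen-7-yl)oxy]acetic acid F2. Perkin–Oglialoro condensation of F2 with commercial 2,4-dihydroxy-5-methoxybenzaldehyde (COc1cc(C=O)c(O)cc1O) in Ac2O/NaOAc at 140 °C builds the second pyranone ring around the ether oxygen already in place. It gives 6-methoxy-3-[(6-methoxy-2-oxo-2H-chromen-7-yl)oxy]-2-oxo-2H-chromen-7-yl acetate F3. Acid-catalysed methanolysis (cat. HCl, MeOH, reflux) then gives 5.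

2. Step 2 (bromination). The risks are radical attack of NBS on the OCH2O group, or traces of HBr stripping the acetal, after which the free phenol brominates at C8. Over-bromination is also possible. The fallback changes the protecting-group strategy, sets out from 1 and comes back at 5. Compound 1 is benzylated (BnBr, K2CO3, DMF) to 7-(benzyloxy)-6-methoxy-2H-chromen-2-one F4. The acid-proof ether allows the classical ionic Br2/NaOAc/AcOH addition–elimination, giving 7-(benzyloxy)-3-bromo-6-methoxy-2H-chromen-2-one F5. Coupling with 1 under the copper conditions of step 3 gives 7-(benzyloxy)-6-methoxy-3-[(6-methoxy-2-oxo-2H-chromen-7-yl)oxy]-2H-chromen-2-one F6. F6 is isolated and debenzylated with BCl3/pentamethylbenzene (CH2Cl2, −78 °C) to 5, at the cost of one extra step.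

3. Step 1 (MOM protection). The risks are hydrolysis of MOMCl and incomplete alkylation. The fallback sets out from 1 and comes back at 2. Instead of alkylating the phenoxide under base, the neutral phenol traps the oxocarbenium ion generated from dimethoxymethane with P2O5 in CHCl3 (acid-mediated transacetalisation). This also avoids the α-chloro ether. No new compound arises (F0).

**Further compounds**
F1 | step 3 | ethyl 2-[(6-methoxy-2-oxo-2H-chromen-7-yl)oxy]acetate | CCOC(=O)COc1cc2oc(=O)ccc2cc1OC
F2 | step 3 | 2-[(6-methoxy-2-oxo-2H-chromen-7-yl)oxy]acetic acid | OC(=O)COc1cc2oc(=O)ccc2cc1OC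
F3 | step 3 | 6-methoxy-3-[(6-methoxy-2-oxo-2H-chromen-7-yl)oxy]-2-oxo-2H-chromen-7-yl acetate | CC(=O)Oc1cc2oc(=O)c(Oc3cc4oc(=O)ccc4cc3OC)cc2cc1OC
F4 | step 2 | 7-(benzyloxy)-6-methoxy-2H-chromen-2-one | COc1cc2ccc(=O)oc2cc1OCc1ccccc1
F5 | step 2 | 7-(benzyloxy)-3-bromo-6-methoxy-2H-chromen-2-one | COc1cc2cc(Br)c(=O)oc2cc1OCc1ccccc1
F6 | step 2 | 7-(benzyloxy)-6-methoxy-3-[(6-methoxy-2-oxo-2H-chromen-7-yl)oxy]-2H-chromen-2-one | COc1cc2cc(Oc3cc4oc(=O)ccc4cc3OC)c(=O)oc2cc1OCc1ccccc1
F0 | step 1 | none | none
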